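Per day, a saturated solution loses a smaller fraction of the charge to the homo dimer, 0.0713 d⁻¹, than the solid can pour into an empty solution, 0.874 d⁻¹.

    starting material ⇌ target (K1 = 0.86, k1 = 1.6 × 10⁻⁴ s⁻¹)
    target ⇌ isomer of the product (K2 = 0.82, k2 = 2.5 × 10⁻⁴ s⁻¹)
    isomer of the product ⇌ starting material (k3 = 6.2 × 10⁻⁶ s⁻¹)
    2 starting material → homo dimer (k4 = 0.0039 M⁻¹ s⁻¹)
    solid substrate ⇌ starting material, rate k5*(cs5 - [starting material]) while solid is left; crystals form when [starting material] > cs5 (cs5 = 2.3 mM, k5 = 2.2 × 10⁻⁴ s⁻¹)

solid substrate 0.050 M; time 2.5 d

* part of the solid substrate that has turned into other species by 2.5 d (what has only dissolved does not count)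
* the target standing at 2.5 d, as a percentage of the solid substrate charged
* the starting material standing at 2.5 d, as a percentage of the solid substrate charged

I counted turnovers in fractions of the charge, starting with a solution held at saturation:

  saturation, s = 4.60%

  passed into homo dimer over the run = 17.8%

That is less than the charge, so I took solid to remain throughout. Starting material and target relax by step 1 with a half-life of 0.556 h, target and isomer of the product by step 2 with one of 0.347 h, both shorter than the run, so I set target and isomer of the product at their equilibrium ratios to starting material. My first conversion was therefore

  25.0%

The weak link was saturation from the first moment. Starting material, as a fraction a, must stand below s, where dissolving balances dimerisation: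

  dissolution coefficient × (s − a) = 2 × dimer constant × charge × a²

  a = 4.28%

I call 0.0616 d⁻¹ the drain, the fraction of the charge passing into homo dimer per day. Target stands at 3.68% and isomer of the product at 3.02%. Dissolving beyond the drain fills the pool of all three, so the shortfall of starting material below a, summed over time as a share of a, comes to about 0.135 d. I took this shortfall as a single exponential with that time, which is an assumption about starting material and not a filling time for the pool. The drain goes as a², so it loses 1.5 of these, a lag of 0.202 d:

  homo dimer = 14.2%

  conversion = 20.8%

The forecast gave a higher conversion than mine, 21.5%, with 3.68% target and 4.28% starting material, holding that "the dissolved species settle within hours into a steady state".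

The simulated flask gave 20.9%, 3.68% and 4.28%, so the forecast's conversion stood 0.60 percentage points high. By 0.250 d dissolving had left 91.4% solid substrate while the pool filled. From 1.25 d to 2.50 d starting material stood at 4.28% while homo dimer rose from 6.49% to 14.2%. In the flask charged with 0.20 M, the same absolute drain is 0.0154 d⁻¹, which gives 3.54% against the 3.55% homo dimer simulated in that flask. The forecast's level needs solid present: left to 25.0 d, this flask held 0% solid substrate and 0.639% starting material.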